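Atom labels used throughout: seven-membered ring C2(H,Me)–C3–C4–C5(OH)–C6(H)–C10(=O)–C11(Me, side chain); five-membered ring C5–C6–C7–C8(OH)–C9(Me2). Intermediates carry the same labels.

## Analysis of the target

Target 28 is a trans-fused hydroazulenone: a cycloheptanone (C2–C3–C4–C5–C6–C10–C11) fused along C5–C6 to a cyclopentane (C5–C6–C7–C8–C9), with a two-carbon chain on C11 that ends in a β-substituted butenolide. It has five stereocentres, C2 (R), C5 (S), C6 (S), C8 (R) and C11 (S). The quaternary C11 sits next to the tertiary C2 with the two methyl groups cis. The C5 hydroxyl is trans to H6 and cis (1,3) to the C8 hydroxyl. The gem-dimethyl carbon C9 lies between the two carbinol carbons, so the C8 hydroxyl is neopentylic, and the C10 carbonyl is flanked by quaternary C11 and the ring-fusion carbon C6. The ketol C5(OH)–C6(H)–C10(=O) is the sensitive part: base can cause retro-aldol cleavage of the ring-fusion bond, dehydration to the C5=C6 enone, or epimerisation at C6. The butenolide tolerates neither Grignard reagents, hydride, hydrogenation nor strong base. The difficulty is a congested seven-membered ketone with an oxygenated ring-fusion carbon, and the relay of configuration between the C2/C11 pair and the C5/C6/C8 triad across C3–C4 and C10. The strategy rests on reading the ketol as the oxygenated, ring-opened form of a cyclopropanol made of C10, C5 and C6. That cyclopropanol is the Kulinkovich product of a C10 ester and a C5=C6 cyclopentene, and the C8 hydroxyl on the same ring can steer titanium.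

## Retrosynthetic reasoning

**28 ⇒ 24 + 25 (side chain–butenolide bond).** The butenolide would not survive the organometallic and oxidative steps, so it is attached last by an sp3–sp2 Negishi coupling of the primary iodide 24 with 4-bromofuran-2(5H)-one 25. The cut leaves a plain two-carbon oxygenated chain on C11 for the whole synthesis.

**24 ⇒ 23 ⇒ 22 ⇒ 21 (functional-group changes only).** The two hydroxyls of iodide 23 are masked as trimethylsilyl ethers in 24 so that the alkylzinc is not protonated. Iodide 23 comes from triol 22 by selective substitution of the only primary hydroxyl, and 22 from the silyl ether 21 under acidic fluoride, because the ketol does not tolerate base.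

**21 ⇒ 19 (C5–O bond traded for the C5–C10 bond).** The β-hydroxy ketone is taken back to the tricyclic cyclopropanol 19. The forward reaction is an aerobic, manganese-catalysed ring opening that passes through the cyclic peroxy hemiketal 20. This replaces a direct seven-membered ring closure by a six-membered one followed by a one-carbon enlargement, and it stores the C6 configuration in the cyclopropane. The forward step must break the internal C5–C10 bond, which is favoured because it gives the tertiary radical. It must also bring oxygen to C5 on the face that C10 leaves. That second point is not guaranteed by closure of the peroxide, because oxygen capture by a tertiary radical is irreversible, so it is treated as a risk of its own.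

**19 ⇒ 18 (C6–C10 and C5–C10, the key disconnection).** Removing both bonds from C10 to the cyclopentane returns the methyl ester 18 tethered through C2–C3–C4 to an (R)-cyclopentenol. The forward reaction is an intramolecular Kulinkovich cyclopropanation. The free C8 hydroxyl is kept as the directing group for titanium. The cut is made here because it turns the hardest ring closure into an ester–alkene coupling with a built-in directing group, and it leaves two fragments of very unequal but low complexity.

**18 ⇒ 11 + 15 (C4–C5, sp3–sp2).** This bond separates the two stereochemical domains. Iodide 11 carries C2 and C11, triflate 15 carries C8. A Negishi coupling joins them without touching any stereocentre, and the trimethylsilyl group on O8 is removed in the same operation.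

**15 ⇒ 14 ⇒ 13 ⇒ 12 (cyclopentene fragment).** The enol triflate can form in one direction only, because C9 is quaternary. The carbinol centre comes from enzymatic desymmetrisation of the achiral dione 12, which needs no auxiliary.

**11 ⇒ 10 ⇒ 9 ⇒ 8 ⇒ 7 (chain from a ring).** The acyclic pair C2/C11 is hard to set in a chain, so it is set on a cyclohexanone and the ring is then cut between C10 and its methylene neighbour. Ketol 8 is cleaved to the methyl ester and an aldehyde, 9, which differentiates the two termini at once. The surplus carbon is then removed by oxidation to acid 10 and decarboxylative iodination to 11.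

**7 ⇒ 6 ⇒ 4 ⇒ 3 ⇒ 2 ⇒ 1 (quaternary centre on the chiral pool).** The silyloxyethyl arm is a shortened allyl group. Allyl and methyl are introduced at C11 by two successive enolate alkylations of (R)-pulegone 1, whose stereocentre becomes C2. The isopropylidene group blocks the other α-position during both alkylations and is removed afterwards by retro-aldol cleavage. The order, methyl first and allyl second, places the allyl group trans to the C2 methyl, as C11 requires.

## Alternatives that were turned down

**Alternative 1: Prins–pinacol ring enlargement.**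
- Disconnection: C7–C8 and C5–C6, with C5 migrating from C10 to C6.
- Forward step: a strong Lewis acid ionises an acetal at C8, a vinyl group on C10 attacks it through C7, and the ring carbon C5 shifts from C10 to C6. This closes the cyclopentane and enlarges a cyclohexane to the cycloheptanone, giving the trans-fused hydroazulenone A1 with silyl and benzyl ethers.
- For it: two C–C bonds, both rings and the C10 ketone appear in one operation. C5 already carries its oxygen and migrates with retention. The reaction type is well established for ring-enlarging cyclopentane annulation. On precedent for the key step, and on the C5 oxygen, it is the stronger plan.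
- Against it: before the step, C5 and C10 must both be fully substituted carbinol carbons side by side on the six-membered ring, next to quaternary C11, and C5 must also carry the neopentyl acetal chain. That demands two additions to hindered carbonyls with control of both configurations. The Lewis acid can also ionise the tertiary C5 silyl ether or the tertiary allylic C10–O bond. C6 and C8 are set only by the preferred geometry of the closure. The benzyl ethers must be removed before the butenolide is present.
- Comparison: the chosen route offers a much simpler, convergent precursor and keeps the C8 hydroxyl free as a control element, at the price of a key step without direct precedent.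

**Alternative 2: photooxygenation of a cyclopentadiene.**
- Disconnection: both C–O bonds, at C5 and C8.
- Forward step: dye-sensitised photooxygenation adds oxygen across C5 and C8 of a bicyclic diene (C5=C6–C7=C8) and gives the endoperoxide A2.
- For it: the cis-1,3 relation of the two oxygens is guaranteed by the bridge. On this point it is stronger than the chosen route, where the face of oxygenation at C5 is the open question.
- Against it: the step forms no C–C bond and closes no carbocycle, so the seven-membered ring, the fused diene and a protected C10 carbinol must all be made first. The face of attack is set only by remote substituents. Bicyclic peroxides of this type are labile to heat and base. After O–O reduction the C6=C7 bond must be reduced with hydrogen delivered trans to the C5 hydroxyl, against the usual directing effect, and C10 must still be oxidised.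
- Comparison: the chosen route builds two rings, two C–C bonds and C6 in its key step and needs fewer redox adjustments afterwards.

**Alternative 3: hydroxyl-directed rhodium hydroacylation.**
- Disconnection: C6–C10.
- Forward step: a cationic rhodium–diphosphine catalyst adds the C10 aldehyde C–H across the C6=C7 bond of a cyclopentenol in which C5 is already the tertiary carbinol. This closes the seven-membered ring and gives the ketol bis(silyl ether) A3.
- For it: the ketol appears directly at the right oxidation level and with full atom economy. C5 is set earlier by a carbonyl addition and C6 by syn delivery from rhodium bound to the C5 hydroxyl. Its control of C5 and its directness are better than in the chosen route.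
- Against it: intramolecular hydroacylation closes five-membered rings reliably. Seven-membered closure onto an internal cyclopentene is rare and competes with decarbonylation, which is especially easy for an α-quaternary acyl–rhodium hydride. The tertiary allylic alcohol may ionise under the cationic metal.
- Comparison: both key steps lie beyond precedent. The chosen one closes a six-membered ring first and enlarges it afterwards, and it uses an ester, which cannot decarbonylate.

Key step: step 14

Assumption: a ketoreductase that reduces one carbonyl of dione 12 to the (R)-carbinol is taken from a commercial enzyme panel, and commercial (R)-pulegone fixes C2.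

## Route

Step 1
Reactants: 1 (R)-pulegone
Product: 2 (5R)-5,6-dimethyl-2-(propan-2-ylidene)cyclohexan-1-one (both C6 epimers)
Conditions: LDA, THF, −78 °C; MeI, −78 → 0 °C
Reagents that add atoms: iodomethane, CI
Why: Kinetic deprotonation of the enone by the lithium amide occurs at the α′-methylene (future C11) and gives the cross-conjugated enolate, which is methylated (enolate alkylation); the new centre is enolised again in step 2, so its configuration does not matter.

Step 2
Reactants: 2 (5R)-5,6-dimethyl-2-(propan-2-ylidene)cyclohexan-1-one
Product: 3 (5R,6S)-5,6-dimethyl-6-(prop-2-en-1-yl)-2-(propan-2-ylidene)cyclohexan-1-one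
Conditions: LDA, THF, −78 → −30 °C; allyl bromide, DMPU, −78 → 0 °C
Reagents that add atoms: allyl bromide, C=CCBr
Why: A second α′-enolisation gives the tetrasubstituted enolate, in which the C2 methyl turns pseudoaxial to avoid allylic 1,2-strain with the C11 methyl; allyl bromide enters on the opposite face, so the allyl group ends trans and the two methyls cis, which is the (S) configuration of C11 (enolate alkylation under 1,2-induction).

Step 3
Reactants: 3 (5R,6S)-5,6-dimethyl-6-(prop-2-en-1-yl)-2-(propan-2-ylidene)cyclohexan-1-one
Product: 4 (2S,3R)-2,3-dimethyl-2-(prop-2-en-1-yl)cyclohexan-1-one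
Conditions: aq. KOH, EtOH, reflux, acetone distilled off
Reagents that add atoms: none
Why: Conjugate addition of hydroxide to the isopropylidene carbon and retro-aldol cleavage remove the blocking group as acetone; the quaternary centre cannot epimerise and C2 is not acidic.

Step 4
Reactants: 4 (2S,3R)-2,3-dimethyl-2-(prop-2-en-1-yl)cyclohexan-1-one
Product: 6 (2S,3R)-2-(2-hydroxyethyl)-2,3-dimethylcyclohexan-1-one, via keto aldehyde 5 (not isolated)
Conditions: O3, CH2Cl2/MeOH, −78 °C; Me2S, −78 °C → rt; NaBH4, −78 °C
Reagents that add atoms: ozone, [O-][O+]=O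
Why: Ozonolysis shortens the allyl group to the acetaldehyde arm, and borohydride at −78 °C reduces the unhindered aldehyde much faster than the α-quaternary ketone.

Step 5
Reactants: 6 (2S,3R)-2-(2-hydroxyethyl)-2,3-dimethylcyclohexan-1-one
Product: 7 (2S,3R)-2-[2-(tert-butyldimethylsilyloxy)ethyl]-2,3-dimethylcyclohexan-1-one
Conditions: TBSCl, imidazole, DMF, rt
Reagents that add atoms: tert-butyldimethylsilyl chloride, CC(C)(C)[Si](C)(C)Cl
Why: Silylation traps the open hydroxy ketone as the primary silyl ether, which withstands every step up to the fluoride treatment in step 16.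

Step 6
Reactants: 7 (2S,3R)-2-[2-(tert-butyldimethylsilyloxy)ethyl]-2,3-dimethylcyclohexan-1-one
Product: 8 (2S,3R)-2-[2-(tert-butyldimethylsilyloxy)ethyl]-6-hydroxy-2,3-dimethylcyclohexan-1-one (both C6 epimers)
Conditions: NaHMDS, THF, −78 °C; 2-(phenylsulfonyl)-3-phenyloxaziridine, −78 °C; aq. NH4Cl
Reagents that add atoms: 2-(phenylsulfonyl)-3-phenyloxaziridine, O=S(=O)(c1ccccc1)N1OC1c1ccccc1
Why: Only the methylene side of the ketone can be enolised, and the enolate is hydroxylated by the N-sulfonyloxaziridine (enolate oxidation); the new carbinol centre is destroyed in step 7.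

Step 7
Reactants: 8 (2S,3R)-2-[2-(tert-butyldimethylsilyloxy)ethyl]-6-hydroxy-2,3-dimethylcyclohexan-1-one
Product: 9 methyl (2S,3R)-2-[2-(tert-butyldimethylsilyloxy)ethyl]-2,3-dimethyl-6-oxohexanoate
Conditions: Pb(OAc)4, MeOH/PhH (1:1), 0 °C → rt
Reagents that add atoms: methanol, CO
Why: Tetravalent lead cleaves the α-ketol through its methyl hemiketal in a glycol-type fragmentation; the ketone carbon leaves as the C10 methyl ester and the carbinol carbon as an aldehyde, so the two chain ends are differentiated in the cleavage itself.

Step 8
Reactants: 9 methyl (2S,3R)-2-[2-(tert-butyldimethylsilyloxy)ethyl]-2,3-dimethyl-6-oxohexanoate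
Product: 10 (4R,5S)-5-[2-(tert-butyldimethylsilyloxy)ethyl]-6-methoxy-4,5-dimethyl-6-oxohexanoic acid
Conditions: NaClO2, NaH2PO4, 2-methylbut-2-ene, t-BuOH/H2O, rt
Reagents that add atoms: sodium chlorite, [Na+].[O-]Cl=O
Why: Pinnick oxidation converts the aldehyde into the acid under buffered conditions that leave the silyl ether, the ester and the stereocentres alone.

Step 9
Reactants: 10 (4R,5S)-5-[2-(tert-butyldimethylsilyloxy)ethyl]-6-methoxy-4,5-dimethyl-6-oxohexanoic acid
Product: 11 methyl (2S,3R)-2-[2-(tert-butyldimethylsilyloxy)ethyl]-5-iodo-2,3-dimethylpentanoate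
Conditions: PhI(OAc)2, I2, PhH, visible light, 60 °C
Reagents that add atoms: iodine, II
Why: Decarboxylative iodination of the Hunsdiecker type: the acyl hypoiodite formed in the flask is cleaved by light, the acyloxy radical loses CO2, and the primary C4 radical takes up iodine faster than it can abstract hydrogen or cyclise.

Step 10
Reactants: 12 2,2-dimethylcyclopentane-1,3-dione
Product: 13 (3R)-3-hydroxy-2,2-dimethylcyclopentan-1-one
Conditions: (R)-selective ketoreductase, NADP+ (cat.), iPrOH, phosphate buffer pH 7, 30 °C
Reagents that add atoms: none
Why: Enzymatic desymmetrising reduction: the active site distinguishes the two enantiotopic faces of a carbonyl and stops at the hydroxy ketone, which sets C8 (R).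

Step 11
Reactants: 13 (3R)-3-hydroxy-2,2-dimethylcyclopentan-1-one
Product: 14 (3R)-2,2-dimethyl-3-(trimethylsilyloxy)cyclopentan-1-one
Conditions: TMSCl, imidazole, CH2Cl2, 0 °C
Reagents that add atoms: chlorotrimethylsilane, C[Si](C)(C)Cl
Why: The hydroxyl is masked for the enolisation; a trimethylsilyl ether is chosen because it can later be removed in the presence of the primary tert-butyldimethylsilyl ether.

Step 12
Reactants: 14 (3R)-2,2-dimethyl-3-(trimethylsilyloxy)cyclopentan-1-one
Product: 15 (4R)-5,5-dimethyl-4-(trimethylsilyloxy)cyclopent-1-en-1-yl trifluoromethanesulfonate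
Conditions: KHMDS, THF, −78 °C; PhNTf2, −78 → 0 °C
Reagents that add atoms: N-phenylbis(trifluoromethanesulfonimide), O=S(=O)(N(c1ccccc1)S(=O)(=O)C(F)(F)F)C(F)(F)F
Why: Enol triflate formation; the enolate can form only towards the methylene (future C6), and β-elimination of the silyloxy group is impossible because the carbon between carbonyl and carbinol is quaternary.

Step 13
Reactants: 11 methyl (2S,3R)-2-[2-(tert-butyldimethylsilyloxy)ethyl]-5-iodo-2,3-dimethylpentanoate; 15 (4R)-5,5-dimethyl-4-(trimethylsilyloxy)cyclopent-1-en-1-yl trifluoromethanesulfonate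
Product: 18 methyl (2S,3R)-2-[2-(tert-butyldimethylsilyloxy)ethyl]-5-[(4R)-4-hydroxy-5,5-dimethylcyclopent-1-en-1-yl]-2,3-dimethylpentanoate, via alkylzinc iodide 16 (not isolated), via trimethylsilyl ether 17 (not isolated)
Conditions: Zn dust (BrCH2CH2Br, TMSCl activation), LiCl, THF, 40 °C; then 15, PdCl2(dppf) (5 mol %), THF/NMP, 50 °C; then K2CO3, MeOH, 0 °C
Reagents that add atoms: none
Why: Negishi coupling: zinc inserts into the primary C–I bond, and the alkylzinc, which tolerates the ester, couples with the enol triflate under palladium catalysis to form C4–C5; mild methanolysis then removes only the trimethylsilyl group, and no stereocentre is involved.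

Step 14
Reactants: 18 methyl (2S,3R)-2-[2-(tert-butyldimethylsilyloxy)ethyl]-5-[(4R)-4-hydroxy-5,5-dimethylcyclopent-1-en-1-yl]-2,3-dimethylpentanoate
Product: 19 (1S,3R,5S,6R,7S,8R)-7-[2-(tert-butyldimethylsilyloxy)ethyl]-2,2,7,8-tetramethyltricyclo[4.4.0.0(1,5)]decane-3,6-diol (atom labels: 2R,5S,6S,8R,10R,11S; cyclopropane C5–C6–C10 on the face of the C8 hydroxyl)
Conditions: Ti(OiPr)4 (1.5 equiv), c-C6H11MgCl (5 equiv, slow addition), THF, 0 °C → rt; aq. NH4Cl
Reagents that add atoms: none
Why: Proposed new method: two equivalents of cyclohexylmagnesium chloride turn Ti(OiPr)4 into the cyclohexene complex of divalent titanium (a titanacyclopropane) and a further equivalent deprotonates the C8 hydroxyl; once the C8 alkoxide is bound to titanium, the weakly held cyclohexene is exchanged for the C5=C6 bond on the face that carries O8, the only face the chelate can reach. The ester carbonyl then inserts into the less hindered Ti–C6 bond (C6–C10), methoxide leaves, and the remaining tertiary Ti–C5 homoenolate adds to the C10 ketone (C5–C10). This last bond closes the cyclopropane by 3-exo-trig attack and, through the C2–C3–C4 tether, the six-membered ring in a 6-exo-trig sense; the reverse order of the two bond formations would give the same product. The closest known reactions are the intramolecular Kulinkovich cyclopropanation of ω-alkenyl esters with terminal alkenes and the intermolecular, homoallylic-alkoxide-directed coupling of esters with disubstituted alkenes; neither has been shown for a trisubstituted cyclopentene or an α-quaternary ester. C5 and C6 are set by syn addition to the alkene face fixed by the C8 alkoxide, so C10 ends cis to the C8 oxygen, and the configuration of C10 follows from the cis fusion of the three-membered ring and from the tether. The step needs face selectivity (secured by the alkoxide), alkene exchange in preference to cyclopropanation by the cyclohexene ligand (that complex reacts only slowly with esters, a hindered one more slowly still), and no Grignard addition to the ester (slow addition and the shielding by the quaternary C11).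

Step 15
Reactants: 19 tricyclic cyclopropanol (as in step 14)
Product: 21 (2R,3aS,5S,6R,8aS)-5-[2-(tert-butyldimethylsilyloxy)ethyl]-2,8a-dihydroxy-1,1,5,6-tetramethyloctahydroazulen-4(1H)-one, via peroxy hemiketal 20 (not isolated)
Conditions: Mn(acac)3 (10 mol %), O2 (1 atm), THF, rt; then thiourea, MeOH, 0 °C → rt
Reagents that add atoms: oxygen, O=O
Why: Trivalent manganese oxidises the cyclopropanol to the cyclopropoxy radical, which breaks the internal C5–C10 bond because this gives the tertiary C5 radical and the seven-membered ketone; the radical takes up O2, the peroxide lying cis to C10 closes onto the ketone to the 1,2-dioxolan-3-ol 20, and thiourea reduces the O–O bond to the ketol (aerobic ring opening of cyclopropanols to β-hydroxy ketones). C6 is untouched, so C10 stays cis to the C8 oxygen; C5 is fixed when O2 is captured, and because that capture is irreversible the closure to 20 does not by itself select the face: oxygen delivered from the manganese held at the C10 oxygen gives the required epimer, while material oxygenated from the other face cannot close, ends as the C5 epimer and is removed by chromatography.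

Step 16
Reactants: 21 (2R,3aS,5S,6R,8aS)-5-[2-(tert-butyldimethylsilyloxy)ethyl]-2,8a-dihydroxy-1,1,5,6-tetramethyloctahydroazulen-4(1H)-one
Product: 22 (2R,3aS,5S,6R,8aS)-2,8a-dihydroxy-5-(2-hydroxyethyl)-1,1,5,6-tetramethyloctahydroazulen-4(1H)-one
Conditions: HF·pyridine, pyridine, THF, 0 °C → rt
Reagents that add atoms: none
Why: Buffered acidic fluoride removes the primary silyl ether without base, which protects the ketol from retro-aldol cleavage, dehydration and C6 epimerisation.

Step 17
Reactants: 22 (2R,3aS,5S,6R,8aS)-2,8a-dihydroxy-5-(2-hydroxyethyl)-1,1,5,6-tetramethyloctahydroazulen-4(1H)-one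
Product: 23 (2R,3aS,5S,6R,8aS)-2,8a-dihydroxy-5-(2-iodoethyl)-1,1,5,6-tetramethyloctahydroazulen-4(1H)-one
Conditions: I2, PPh3, imidazole, CH2Cl2, 0 °C
Reagents that add atoms: iodine, II
Why: Appel-type iodination: only the primary alkoxyphosphonium ion is displaced by iodide, since the neopentylic secondary and the tertiary hydroxyl cannot undergo substitution at 0 °C.

Step 18
Reactants: 23 (2R,3aS,5S,6R,8aS)-2,8a-dihydroxy-5-(2-iodoethyl)-1,1,5,6-tetramethyloctahydroazulen-4(1H)-one
Product: 24 (2R,3aS,5S,6R,8aS)-5-(2-iodoethyl)-1,1,5,6-tetramethyl-2,8a-bis(trimethylsilyloxy)octahydroazulen-4(1H)-one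
Conditions: 1-(trimethylsilyl)imidazole (excess), CH2Cl2, rt → 40 °C
Reagents that add atoms: 1-(trimethylsilyl)imidazole, C[Si](C)(C)n1ccnc1
Why: The neutral silyl donor silylates hindered secondary and tertiary hydroxyls without forming the enol silane of the ketone, so C6 is not put at risk; the silyl ethers keep the alkylzinc of step 19 from being protonated.

Step 19
Reactants: 24 (2R,3aS,5S,6R,8aS)-5-(2-iodoethyl)-1,1,5,6-tetramethyl-2,8a-bis(trimethylsilyloxy)octahydroazulen-4(1H)-one; 25 4-bromofuran-2(5H)-one
Product: 28 (2R,3aS,5S,6R,8aS)-2,8a-dihydroxy-1,1,5,6-tetramethyl-5-[2-(5-oxo-2,5-dihydrofuran-3-yl)ethyl]octahydroazulen-4(1H)-one, via alkylzinc iodide 26 (not isolated), via bis(trimethylsilyl) ether 27 (not isolated)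
Conditions: Zn dust (activated), LiCl, THF, 40 °C; then 25, PdCl2(dppf) (5 mol %), THF/NMP, rt → 40 °C; then citric acid, MeOH, rt
Reagents that add atoms: none
Why: Negishi coupling of the primary alkylzinc, which does not add to the ketone, with the β-bromobutenolide; the bidentate phosphine suppresses β-hydride elimination, and mild acidic methanolysis removes both trimethylsilyl ethers without touching the ketol or the lactone.

## Compound list

1 | (R)-pulegone, (5R)-5-methyl-2-(propan-2-ylidene)cyclohexan-1-one | C[C@@H]1CCC(=C(C)C)C(=O)C1 | starting material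
2 | (5R)-5,6-dimethyl-2-(propan-2-ylidene)cyclohexan-1-one (C6 epimers) | C[C@@H]1CCC(=C(C)C)C(=O)C1C | intermediate
3 | (5R,6S)-5,6-dimethyl-6-(prop-2-en-1-yl)-2-(propan-2-ylidene)cyclohexan-1-one | C[C@@H]1CCC(=C(C)C)C(=O)[C@@]1(C)CC=C | intermediate
4 | (2S,3R)-2,3-dimethyl-2-(prop-2-en-1-yl)cyclohexan-1-one | C[C@@H]1CCCC(=O)[C@@]1(C)CC=C | intermediate
5 | 2-[(1S,2R)-1,2-dimethyl-6-oxocyclohexyl]acetaldehyde | C[C@@H]1CCCC(=O)[C@@]1(C)CC=O | intermediate (not isolated)
6 | (2S,3R)-2-(2-hydroxyethyl)-2,3-dimethylcyclohexan-1-one | C[C@@H]1CCCC(=O)[C@@]1(C)CCO | intermediate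
7 | (2S,3R)-2-[2-(tert-butyldimethylsilyloxy)ethyl]-2,3-dimethylcyclohexan-1-one | C[C@@H]1CCCC(=O)[C@@]1(C)CCO[Si](C)(C)C(C)(C)C | intermediate
8 | (2S,3R)-2-[2-(tert-butyldimethylsilyloxy)ethyl]-6-hydroxy-2,3-dimethylcyclohexan-1-one (C6 epimers) | C[C@@H]1CCC(O)C(=O)[C@@]1(C)CCO[Si](C)(C)C(C)(C)C | intermediate
9 | methyl (2S,3R)-2-[2-(tert-butyldimethylsilyloxy)ethyl]-2,3-dimethyl-6-oxohexanoate | COC(=O)[C@@](C)(CCO[Si](C)(C)C(C)(C)C)[C@H](C)CCC=O | intermediate
10 | (4R,5S)-5-[2-(tert-butyldimethylsilyloxy)ethyl]-6-methoxy-4,5-dimethyl-6-oxohexanoic acid | COC(=O)[C@@](C)(CCO[Si](C)(C)C(C)(C)C)[C@H](C)CCC(=O)O | intermediate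
11 | methyl (2S,3R)-2-[2-(tert-butyldimethylsilyloxy)ethyl]-5-iodo-2,3-dimethylpentanoate | COC(=O)[C@@](C)(CCO[Si](C)(C)C(C)(C)C)[C@H](C)CCI | intermediate
12 | 2,2-dimethylcyclopentane-1,3-dione | CC1(C)C(=O)CCC1=O | starting material
13 | (3R)-3-hydroxy-2,2-dimethylcyclopentan-1-one | O=C1CC[C@@H](O)C1(C)C | intermediate
14 | (3R)-2,2-dimethyl-3-(trimethylsilyloxy)cyclopentan-1-one | O=C1CC[C@@H](O[Si](C)(C)C)C1(C)C | intermediate
15 | (4R)-5,5-dimethyl-4-(trimethylsilyloxy)cyclopent-1-en-1-yl trifluoromethanesulfonate | FC(F)(F)S(=O)(=O)OC1=CC[C@@H](O[Si](C)(C)C)C1(C)C | intermediate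
16 | {(3R,4S)-6-(tert-butyldimethylsilyloxy)-4-(methoxycarbonyl)-3,4-dimethylhexyl}zinc iodide | COC(=O)[C@@](C)(CCO[Si](C)(C)C(C)(C)C)[C@H](C)CC[Zn]I | intermediate (not isolated)
17 | methyl (2S,3R)-2-[2-(tert-butyldimethylsilyloxy)ethyl]-5-[(4R)-5,5-dimethyl-4-(trimethylsilyloxy)cyclopent-1-en-1-yl]-2,3-dimethylpentanoate | COC(=O)[C@@](C)(CCO[Si](C)(C)C(C)(C)C)[C@H](C)CCC1=CC[C@@H](O[Si](C)(C)C)C1(C)C | intermediate (not isolated)
18 | methyl (2S,3R)-2-[2-(tert-butyldimethylsilyloxy)ethyl]-5-[(4R)-4-hydroxy-5,5-dimethylcyclopent-1-en-1-yl]-2,3-dimethylpentanoate | COC(=O)[C@@](C)(CCO[Si](C)(C)C(C)(C)C)[C@H](C)CCC1=CC[C@@H](O)C1(C)C | intermediate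
19 | (1S,3R,5S,6R,7S,8R)-7-[2-(tert-butyldimethylsilyloxy)ethyl]-2,2,7,8-tetramethyltricyclo[4.4.0.0(1,5)]decane-3,6-diol | C[C@@H]1CC[C@]23[C@H](C[C@@H](O)C2(C)C)[C@@]3(O)[C@@]1(C)CCO[Si](C)(C)C(C)(C)C | intermediate
20 | cyclic peroxy hemiketal: C5–O–O–C10(OH) bridge (1,2-dioxolan-3-ol) on the hydroazulene skeleton of 21, bridge cis to the C8 hydroxyl (atom labels 2R,5S,6S,8R,10S,11S) | C[C@@H]1CC[C@@]23OO[C@@](O)([C@H]3C[C@@H](O)C2(C)C)[C@@]1(C)CCO[Si](C)(C)C(C)(C)C | intermediate (not isolated)
21 | (2R,3aS,5S,6R,8aS)-5-[2-(tert-butyldimethylsilyloxy)ethyl]-2,8a-dihydroxy-1,1,5,6-tetramethyloctahydroazulen-4(1H)-one | C[C@@H]1CC[C@]2(O)[C@H](C[C@@H](O)C2(C)C)C(=O)[C@@]1(C)CCO[Si](C)(C)C(C)(C)C | intermediate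
22 | (2R,3aS,5S,6R,8aS)-2,8a-dihydroxy-5-(2-hydroxyethyl)-1,1,5,6-tetramethyloctahydroazulen-4(1H)-one | C[C@@H]1CC[C@]2(O)[C@H](C[C@@H](O)C2(C)C)C(=O)[C@@]1(C)CCO | intermediate
23 | (2R,3aS,5S,6R,8aS)-2,8a-dihydroxy-5-(2-iodoethyl)-1,1,5,6-tetramethyloctahydroazulen-4(1H)-one | C[C@@H]1CC[C@]2(O)[C@H](C[C@@H](O)C2(C)C)C(=O)[C@@]1(C)CCI | intermediate
24 | (2R,3aS,5S,6R,8aS)-5-(2-iodoethyl)-1,1,5,6-tetramethyl-2,8a-bis(trimethylsilyloxy)octahydroazulen-4(1H)-one | C[C@@H]1CC[C@]2(O[Si](C)(C)C)[C@H](C[C@@H](O[Si](C)(C)C)C2(C)C)C(=O)[C@@]1(C)CCI | intermediate
25 | 4-bromofuran-2(5H)-one | O=C1C=C(Br)CO1 | starting material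
26 | alkylzinc iodide of 24 (C–I replaced by C–ZnI) | C[C@@H]1CC[C@]2(O[Si](C)(C)C)[C@H](C[C@@H](O[Si](C)(C)C)C2(C)C)C(=O)[C@@]1(C)CC[Zn]I | intermediate (not isolated)
27 | bis(trimethylsilyl) ether of 28 at O5 and O8 | C[C@@H]1CC[C@]2(O[Si](C)(C)C)[C@H](C[C@@H](O[Si](C)(C)C)C2(C)C)C(=O)[C@@]1(C)CCC1=CC(=O)OC1 | intermediate (not isolated)
28 | (2R,3aS,5S,6R,8aS)-2,8a-dihydroxy-1,1,5,6-tetramethyl-5-[2-(5-oxo-2,5-dihydrofuran-3-yl)ethyl]octahydroazulen-4(1H)-one | C[C@@H]1CC[C@]2(O)[C@H](C[C@@H](O)C2(C)C)C(=O)[C@@]1(C)CCC1=CC(=O)OC1 | target

## Step count and least certain steps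

Total: 19 steps. Longest linear sequence: 16 steps (steps 1–9 and 13–19); steps 10–12 form the three-step side branch.

**Step 14 (the proposed new method).** The most likely failure is that alkene exchange does not take place. The trisubstituted cyclopentene, flanked by a quaternary carbon, may not displace cyclohexene from titanium, so the ester would be cyclopropanated by the cyclohexene ligand, attacked by the Grignard reagent or returned unchanged. Ring opening of the strained cyclopropanol during work-up is a second danger.
The fallback uses known reactions, sets out from 18 and returns at 21.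
- The methyl ester of 18 would be cleaved with KOSiMe3 (THF, 50 °C) to the carboxylic acid F1.
- Trifluoroacetic anhydride (CH2Cl2, 0 °C → rt) would activate the acid for a Friedel–Crafts-type acylation of the alkene at C6. This closes the seven-membered ring directly, with loss of the C6 proton, and gives the enone trifluoroacetate F2.
- K2CO3 in methanol would free the C8 hydroxyl to give the enone F3 (C5=C6 conjugated with C10=O).
- Nucleophilic epoxidation (tert-butyl hydroperoxide, benzyltrimethylammonium hydroxide, toluene), with the peroxide anion hydrogen-bonded to the C8 hydroxyl, would give the epoxy ketone F4 with the oxirane on that face.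
- SmI2 (THF/MeOH, −78 °C) would cleave the C6–O bond to give 21. C6 is then set by protonation of the samarium enolate and no longer by a stereospecific transfer.

**Step 15.** The likely failure is poor facial selectivity when the planar C5 radical captures oxygen. The face needed is the one that also carries C10 and the C8 oxygen, and it is not the less hindered one. Partial retro-aldol cleavage during the reduction is a lesser risk.
The fallback sets out from 19 and returns at 21.
- Opening with Mn(OAc)3 in the presence of Cu(OAc)2 (AcOH/MeCN, argon) would generate the same C5 radical. Divalent copper oxidises it to the alkene, and after brief treatment with DBU the conjugated enone F3 is obtained.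
- Phenylboronic acid with a secondary amine catalyst would form the boronic hemiester at O8. Its hydroxyl adds to C5 in an intramolecular oxa-Michael reaction that can only reach the face of O8, giving the cyclic phenylboronate F5. Protonation at C6 is expected on the face opposite the bridge.
- Exchange with pinacol would release 21.

**Step 2.** The likely failure is competing γ-deprotonation of the enone. The α′-hydrogen is now tertiary and hindered, so the extended dienolate may form and be alkylated at the carbon bearing the isopropylidene group. O-allylation is a lesser risk.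
The fallback sets out from 2 and returns at 4.
- Retro-aldol cleavage of 2 (aq. HCl, reflux) would give (3R)-2,3-dimethylcyclohexan-1-one F6.
- TMSCl, NaI and Et3N in MeCN would convert it into the more substituted silyl enol ether F7.
- MeLi (THF, 0 °C) would release the tetrasubstituted lithium enolate regiospecifically, and allyl bromide would alkylate it trans to the C2 methyl.

**Step 9.** The likely failures are loss of the silyl ether under the iodine and acid generated in the flask, and hydrogen abstraction by the primary radical in place of iodine capture.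
The fallback sets out from 9 and returns at 11.
- The aldehyde 9 would be converted with TBSOTf and Et3N into its silyl enol ether F8.
- Ozonolysis (Me2S work-up) would remove one carbon and give the aldehyde F9.
- NaBH4 at −78 °C would give the alcohol F10, which is used at once because it can lactonise.
- I2, PPh3 and imidazole would then give 11.

**Step 19.** The likely failures are slow zinc insertion next to the two silyl ethers, protonation of the alkylzinc after partial desilylation, and β-hydride elimination in the palladium cycle.
The fallback sets out from 23, omits step 18 and returns at 28. It is a nickel-catalysed reductive cross-electrophile coupling of the iodide 23 with 25 (NiBr2(dme), 4,4′-di-tert-butyl-2,2′-bipyridine, Mn powder, DMA, rt). This forms no organozinc and tolerates free hydroxyls.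

## Further compounds

F1 | step 14 | (2S,3R)-2-[2-(tert-butyldimethylsilyloxy)ethyl]-5-[(4R)-4-hydroxy-5,5-dimethylcyclopent-1-en-1-yl]-2,3-dimethylpentanoic acid | OC(=O)[C@@](C)(CCO[Si](C)(C)C(C)(C)C)[C@H](C)CCC1=CC[C@@H](O)C1(C)C
F2 | step 14 | trifluoroacetate (at O8) of enone F3 | C[C@@H]1CCC2=C(C[C@@H](OC(=O)C(F)(F)F)C2(C)C)C(=O)[C@@]1(C)CCO[Si](C)(C)C(C)(C)C
F3 | step 14 | (2R,5S,6R)-5-[2-(tert-butyldimethylsilyloxy)ethyl]-2-hydroxy-1,1,5,6-tetramethyl-2,3,5,6,7,8-hexahydroazulen-4(1H)-one | C[C@@H]1CCC2=C(C[C@@H](O)C2(C)C)C(=O)[C@@]1(C)CCO[Si](C)(C)C(C)(C)C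
F4 | step 14 | C5–C6 epoxide of F3, oxirane on the face of the C8 hydroxyl | C[C@@H]1CC[C@]23O[C@]2(C[C@@H](O)C3(C)C)C(=O)[C@@]1(C)CCO[Si](C)(C)C(C)(C)C
F5 | step 15 | cyclic phenylboronate bridging O5 and O8 of 21 | C[C@@H]1CC[C@]23OB(c4ccccc4)O[C@H](C[C@@H]2C(=O)[C@@]1(C)CCO[Si](C)(C)C(C)(C)C)C3(C)C
F6 | step 2 | (3R)-2,3-dimethylcyclohexan-1-one (C2 epimers) | C[C@@H]1CCCC(=O)C1C
F7 | step 2 | [(3R)-2,3-dimethylcyclohex-1-en-1-yl]oxy(trimethyl)silane | C[C@@H]1CCCC(O[Si](C)(C)C)=C1C
F8 | step 9 | methyl (2S,3R)-6-(tert-butyldimethylsilyloxy)-2-[2-(tert-butyldimethylsilyloxy)ethyl]-2,3-dimethylhex-5-enoate (E/Z) | COC(=O)[C@@](C)(CCO[Si](C)(C)C(C)(C)C)[C@H](C)CC=CO[Si](C)(C)C(C)(C)C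
F9 | step 9 | methyl (2S,3R)-2-[2-(tert-butyldimethylsilyloxy)ethyl]-2,3-dimethyl-5-oxopentanoate | COC(=O)[C@@](C)(CCO[Si](C)(C)C(C)(C)C)[C@H](C)CC=O
F10 | step 9 | methyl (2S,3R)-2-[2-(tert-butyldimethylsilyloxy)ethyl]-5-hydroxy-2,3-dimethylpentanoate | COC(=O)[C@@](C)(CCO[Si](C)(C)C(C)(C)C)[C@H](C)CCO
F0 | step 19 | none | none
A1 | alternative 1 | trans-fused hydroazulenone with C5 trimethylsilyl ether, C8 benzyl ether and benzyl-protected side chain | C[C@@H]1CC[C@]2(O[Si](C)(C)C)[C@H](C[C@@H](OCc3ccccc3)C2(C)C)C(=O)[C@@]1(C)CCOCc1ccccc1
A2 | alternative 2 | endoperoxide bridging C5 and C8, C10 triethylsilyl ether, tert-butyldiphenylsilyl-protected side chain | C[C@@H]1CC[C@]23OO[C@H](C=C2[C@@H](O[Si](CC)(CC)CC)[C@@]1(C)CCO[Si](c1ccccc1)(c1ccccc1)C(C)(C)C)C3(C)C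
A3 | alternative 3 | trans-fused hydroazulenone with free C5 hydroxyl and tert-butyldimethylsilyl ethers at O8 and on the side chain | C[C@@H]1CC[C@]2(O)[C@H](C[C@@H](O[Si](C)(C)C(C)(C)C)C2(C)C)C(=O)[C@@]1(C)CCO[Si](C)(C)C(C)(C)C
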